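**Plan**

- Numbering (labdane): ring A = C1–C5 and C10, ring B = C5–C10; C11–C12 link C9 to the butenolide C13–C16; C17 on C8; C18 (α) and C19 (β) on C4; C20 on C10.
- The retrosynthesis cuts, in this order, C12–C13 (butenolide coupling), C11=C12 (from a C11 lactol), C4–C18 and C4–C19, C8–C17, then C9–C10 (ring B), C8–C9 and C5–C6.
- Enabling feature: the quaternary C10 sits between C5 and C9, C4 and C8 carry only one-carbon units (C18/C19, C17) and C9 carries C11. C4 and C8 can therefore be ketones and C11 an ester, giving a 4,8-dioxodecalin-9-carboxylate whose only fixed stereocentre is C10.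
- Forward: ring A is bought as a cyclohexenone, the C6–C8 chain is attached at C5 and grown into a β-keto ester (C9, C11), and ring B closes by conjugate addition of C9 to C10. C17, C19, C18, C12 and the butenolide follow.
- Stereochemistry: C10 comes from the chiral catalyst in the ring closure; C5, C8 and C9 from base equilibration to the trans-fused, all-equatorial arrangement; C4 from equatorial methylation of an aldehyde enolate anti to the axial C20 methyl.

Key step: step 5

Assumption: the quinine-derived catalyst of step 5 is taken to give the 10β-methyl series; if the sense of induction proves opposite, its quinidine-derived pseudoenantiomer replaces it.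
Remark: 9 is written as its keto tautomer; it should exist largely as the C8 enol, which changes nothing in what follows.

**Route**

Step 1
Reactants: 1 ethyl 2-methyl-4-oxocyclohex-2-ene-1-carboxylate; 2 2-(2-bromoethyl)-1,3-dioxolane
Product: 3 ethyl 3-[2-(1,3-dioxolan-2-yl)ethyl]-2-methyl-4-oxocyclohex-2-ene-1-carboxylate
Conditions: KOtBu, t-BuOH, NaI (cat.), reflux
Reagents that add atoms: none
Why: Alkylation of the extended enolate of this vinylogous β-keto ester with a primary bromide is known to occur mainly at ring carbon 3 (α to the ketone), which places the C6–C8 chain on the future C5.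

Step 2
Reactants: 3 ethyl 3-[2-(1,3-dioxolan-2-yl)ethyl]-2-methyl-4-oxocyclohex-2-ene-1-carboxylate
Product: 5 2-[2-(1,3-dioxolan-2-yl)ethyl]-3-methylcyclohex-2-en-1-one, via the potassium carboxylate 4 (not isolated)
Conditions: KOH, EtOH/H2O, reflux
Reagents that add atoms: none
Why: Saponification followed by decarboxylation of the vinylogous β-keto carboxylate is the standard passage from such alkylated esters to 2-alkyl-3-methylcyclohex-2-enones, and the dioxolane is stable to base.

Step 3
Reactants: 5 2-[2-(1,3-dioxolan-2-yl)ethyl]-3-methylcyclohex-2-en-1-one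
Product: 6 3-(2-methyl-6-oxocyclohex-1-en-1-yl)propanal
Conditions: 1 M HCl, THF, rt
Reagents that add atoms: water, O
Why: Mild acid-catalysed acetal hydrolysis should free the aldehyde without touching the enone.

Step 4
Reactants: 6 3-(2-methyl-6-oxocyclohex-1-en-1-yl)propanal; 7 tert-butyl diazoacetate
Product: 8 tert-butyl 5-(2-methyl-6-oxocyclohex-1-en-1-yl)-3-oxopentanoate
Conditions: SnCl2 (10 mol%), CH2Cl2, rt
Reagents that add atoms: none
Why: In the Roskamp homologation the Lewis acid-activated aldehyde takes up the diazo ester and a 1,2-hydride shift with loss of N2 gives the β-keto ester, the enone ketone being far less electrophilic; the tert-butyl ester is chosen so that C11 can later be told apart from C17.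

Step 5
Reactants: 8 tert-butyl 5-(2-methyl-6-oxocyclohex-1-en-1-yl)-3-oxopentanoate
Product: 9 tert-butyl 10β-methyl-4,8-dioxo-5αH-trans-decalin-9β-carboxylate
Conditions: 1-[3,5-bis(trifluoromethyl)phenyl]-3-[(8α,9S)-6′-methoxycinchonan-9-yl]thiourea (10 mol%), toluene, 40 °C
Reagents that add atoms: none
Why: Proposed new method: the quinuclidine nitrogen of the catalyst deprotonates the doubly activated C9 methylene of 8 while the thiourea hydrogen-bonds to the C4 carbonyl, so the bound enolate adds to the β-carbon C10 of the tethered enone and the resulting C4 enolate is protonated at C5. The closest known reaction types are the base-mediated intramolecular Michael addition of β-keto esters to 2-alkylcyclohex-2-enones, which gives such decalins as racemates, and amine–thiourea-catalysed enantioselective Michael additions of β-keto esters to less substituted enones; what is new is the enantioselective attack on a tetrasubstituted enone to form a quaternary carbon. Ring B (C5–C10) closes in the 6-endo-trig mode, both carbons of the acceptor alkene lying inside the new ring. C10 is set by the catalyst, which decides the enone face that C9 approaches; C5 and C9 are α to carbonyl groups and should settle under the amine base as the trans ring fusion with the ester equatorial. The step needs enantiofacial selectivity at C10 and conjugate in preference to carbonyl addition: the first rests on the two-point binding of enolate and enone, the second on the reversibility of the competing aldol and on C9 being the only carbon the amine can deprotonate.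

Step 6
Reactants: 9 tert-butyl 10β-methyl-4,8-dioxo-5αH-trans-decalin-9β-carboxylate
Product: 10 tert-butyl 10β-methyl-4-oxo-8-(trifluoromethanesulfonyloxy)-5αH-Δ8-octalin-9-carboxylate
Conditions: NaH, PhNTf2, THF, 0 °C to rt
Reagents that add atoms: N-phenylbis(trifluoromethanesulfonimide), O=S(=O)(N(c1ccccc1)S(=O)(=O)C(F)(F)F)C(F)(F)F
Why: Only the β-keto ester is acidic enough for one equivalent of NaH, and O-sulfonylation of its sodium enolate is the usual route to β-triflyloxy enoates, so the C4 ketone should stay untouched.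

Step 7
Reactants: 10 tert-butyl 10β-methyl-4-oxo-8-(trifluoromethanesulfonyloxy)-5αH-Δ8-octalin-9-carboxylate
Product: 11 9-tert-butyl 8-methyl 10β-methyl-4-oxo-5αH-Δ8-octalin-8,9-dicarboxylate
Conditions: Pd(OAc)2 (5 mol%), dppp (6 mol%), CO (1 atm), MeOH, Et3N, DMF, 60 °C
Reagents that add atoms: carbon monoxide, [C-]#[O+]; methanol, CO
Why: Palladium-catalysed methoxycarbonylation of enol triflates is reliable and brings in C17 at the carboxyl level, so that C8 becomes an epimerisable centre in the next step.

Step 8
Reactants: 11 9-tert-butyl 8-methyl 10β-methyl-4-oxo-5αH-Δ8-octalin-8,9-dicarboxylate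
Product: 13 9-tert-butyl 8-methyl 10β-methyl-4-oxo-5αH-trans-decalin-8α,9β-dicarboxylate, via the epimer mixture 12 (not isolated)
Conditions: Mg, MeOH, 0 °C to rt; then NaOMe (cat.), MeOH, 50 °C
Reagents that add atoms: none
Why: Dissolving-metal conjugate reduction with Mg in MeOH saturates the doubly activated alkene far more readily than it attacks an isolated ketone, and methoxide equilibration of the two α-ester centres (and of C5 next to the ketone) should leave the all-equatorial isomer with 8α-ester, 9β-ester and trans ring fusion.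

Step 9
Reactants: 13 9-tert-butyl 8-methyl 10β-methyl-4-oxo-5αH-trans-decalin-8α,9β-dicarboxylate
Product: 15 9-tert-butyl 8-methyl 4-formyl-10β-methyl-5αH-trans-decalin-8α,9β-dicarboxylate (C4 epimers), via the enol ether 14 (not isolated)
Conditions: Ph3P(CH2OMe)Cl, KOtBu, THF, 0 °C to rt; then 1 M HCl, THF, rt
Reagents that add atoms: (methoxymethyl)triphenylphosphonium chloride, COC[P+](c1ccccc1)(c1ccccc1)c1ccccc1.[Cl-]; water, O
Why: Wittig methoxymethylenation of the C4 ketone and hydrolysis of the enol ether is the standard one-carbon homologation to the aldehyde (C19); the C4 configuration is immaterial because this centre is deprotonated in the next step, and C5 stays trans once C4 is no longer a ketone.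

Step 10
Reactants: 15 9-tert-butyl 8-methyl 4-formyl-10β-methyl-5αH-trans-decalin-8α,9β-dicarboxylate
Product: 16 9-tert-butyl 8-methyl 4β-formyl-4α,10β-dimethyl-5αH-trans-decalin-8α,9β-dicarboxylate
Conditions: MeI, KOtBu, THF, 0 °C
Reagents that add atoms: iodomethane, CI
Why: α-Methylation of the aldehyde potassium enolate (the esters are far less acidic) should occur from the equatorial α face because the axial β face of C4 is shielded by the 1,3-diaxial C20 methyl, giving 4α-CH3 and 4β-CHO as known for 4-acyl enolates of 10-methyl-trans-decalins.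

Step 11
Reactants: 16 9-tert-butyl 8-methyl 4β-formyl-4α,10β-dimethyl-5αH-trans-decalin-8α,9β-dicarboxylate
Product: 17 9β-(tert-butoxycarbonyl)-8α-(methoxycarbonyl)-4α,10β-dimethyl-5αH-trans-decalin-4β-carboxylic acid
Conditions: NaClO2, NaH2PO4, 2-methylbut-2-ene, t-BuOH/H2O, rt
Reagents that add atoms: sodium chlorite, [Na+].[O-]Cl=O
Why: Pinnick oxidation converts even hindered, non-enolisable aldehydes into acids under buffered conditions that leave both esters alone.

Step 12
Reactants: 17 9β-(tert-butoxycarbonyl)-8α-(methoxycarbonyl)-4α,10β-dimethyl-5αH-trans-decalin-4β-carboxylic acid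
Product: 18 9β-(tert-butoxycarbonyl)-8α-(hydroxymethyl)-4α,10β-dimethyl-5αH-trans-decalin-4β-carboxylic acid
Conditions: LiBH4, THF, 0 °C
Reagents that add atoms: none
Why: LiBH4 reduces the secondary methyl ester (C17), whereas the tert-butyl ester next to the quaternary C10 and the lithium carboxylate of the neopentyl acid are expected to be inert at this temperature.

Step 13
Reactants: 18 9β-(tert-butoxycarbonyl)-8α-(hydroxymethyl)-4α,10β-dimethyl-5αH-trans-decalin-4β-carboxylic acid
Product: 19 4α,10β-dimethyl-5αH-trans-decalin-4β-carboxylic acid bearing a trans-fused γ-lactone across C8/C9 (C9β–C11(=O)–O–C17H2–C8α)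
Conditions: TsOH·H2O (20 mol%), toluene, 90 °C
Reagents that add atoms: none
Why: Acid-catalysed loss of isobutene from the tert-butyl ester and lactonisation onto the neighbouring hydroxymethyl group should give the trans-fused γ-lactone, in which C11 (carbonyl) and C17 (alkoxy carbon) now differ in oxidation level.

Step 14
Reactants: 19 the lactone acid
Product: 20 4-methoxybenzyl ester of lactone acid 19
Conditions: 4-methoxybenzyl chloride, Cs2CO3, DMF, rt
Reagents that add atoms: 4-methoxybenzyl chloride, COc1ccc(CCl)cc1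
Why: O-Alkylation of the caesium carboxylate is insensitive to the hindrance around C19 and gives an ester that resists hydride, ylide and borane reagents yet is cleaved by acid at the end.

Step 15
Reactants: 20 4-methoxybenzyl ester of lactone acid 19
Product: 21 the corresponding lactol (C11 hemiacetal, anomer mixture)
Conditions: i-Bu2AlH (1.2 equiv), CH2Cl2, −78 °C; aq. potassium sodium tartrate
Reagents that add atoms: none
Why: Partial reduction of a γ-lactone to the lactol at low temperature is standard, and the axial neopentyl ester at C4 is too hindered to compete.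

Step 16
Reactants: 21 the lactol
Product: 22 4-methoxybenzyl 9β-ethenyl-8α-(hydroxymethyl)-4α,10β-dimethyl-5αH-trans-decalin-4β-carboxylate
Conditions: Ph3PCH3Br, KOtBu, THF, 0 to 50 °C
Reagents that add atoms: methyltriphenylphosphonium bromide, C[P+](c1ccccc1)(c1ccccc1)c1ccccc1.[Br-]
Why: Wittig methylenation of the open hydroxy aldehyde form of the lactol installs C12 and frees the C17 hydroxyl in one operation, and any epimerisation at C9 leads to the equatorial 9β aldehyde, which is the one required.

Step 17
Reactants: 22 the vinyl alcohol; 23 3-bromofuran-2(5H)-one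
Product: 25 4-methoxybenzyl ester of the target acid, via the B-alkyl-9-BBN adduct 24 (not isolated)
Conditions: 9-BBN (2.5 equiv), THF, 0 °C to rt; then 23, PdCl2(dppf) (5 mol%), AsPh3 (10 mol%), Cs2CO3, DMF/H2O, rt
Reagents that add atoms: none
Why: Anti-Markovnikov hydroboration of the vinyl group (one further equivalent of borane is taken up by the hydroxyl) followed by B-alkyl Suzuki–Miyaura coupling, a reaction established for α-halo-α,β-unsaturated carbonyl compounds including α-bromobutenolides, forms C12–C13 and delivers the butenolide intact.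

Step 18
Reactants: 25 4-methoxybenzyl ester of the target acid
Product: 26 (1S,4aR,5S,6R,8aR)-6-(hydroxymethyl)-1,4a-dimethyl-5-[2-(2-oxo-2,5-dihydrofuran-3-yl)ethyl]decahydronaphthalene-1-carboxylic acid
Conditions: TFA, anisole, CH2Cl2, 0 °C; aq. NaHCO3 work-up
Reagents that add atoms: none
Why: Acidolysis of the 4-methoxybenzyl ester proceeds by O–benzyl cleavage, so the hindered acid is freed under conditions that the butenolide and the primary alcohol tolerate.

**Compound list**

1 | ethyl 2-methyl-4-oxocyclohex-2-ene-1-carboxylate (racemic) | CCOC(=O)C1CCC(=O)C=C1C | starting material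
2 | 2-(2-bromoethyl)-1,3-dioxolane | BrCCC1OCCO1 | starting material
3 | ethyl 3-[2-(1,3-dioxolan-2-yl)ethyl]-2-methyl-4-oxocyclohex-2-ene-1-carboxylate (racemic) | CCOC(=O)C1CCC(=O)C(CCC2OCCO2)=C1C | intermediate
4 | potassium 3-[2-(1,3-dioxolan-2-yl)ethyl]-2-methyl-4-oxocyclohex-2-ene-1-carboxylate | [K+].[O-]C(=O)C1CCC(=O)C(CCC2OCCO2)=C1C | intermediate
5 | 2-[2-(1,3-dioxolan-2-yl)ethyl]-3-methylcyclohex-2-en-1-one | CC1=C(CCC2OCCO2)C(=O)CCC1 | intermediate
6 | 3-(2-methyl-6-oxocyclohex-1-en-1-yl)propanal | CC1=C(CCC=O)C(=O)CCC1 | intermediate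
7 | tert-butyl diazoacetate | [N-]=[N+]=CC(=O)OC(C)(C)C | starting material
8 | tert-butyl 5-(2-methyl-6-oxocyclohex-1-en-1-yl)-3-oxopentanoate | CC1=C(CCC(=O)CC(=O)OC(C)(C)C)C(=O)CCC1 | intermediate
9 | tert-butyl 10β-methyl-4,8-dioxo-5αH-trans-decalin-9β-carboxylate | C[C@]12CCCC(=O)[C@@H]1CCC(=O)[C@@H]2C(=O)OC(C)(C)C | intermediate
10 | tert-butyl 10β-methyl-4-oxo-8-(trifluoromethanesulfonyloxy)-5αH-Δ8-octalin-9-carboxylate | C[C@]12CCCC(=O)[C@@H]1CCC(OS(=O)(=O)C(F)(F)F)=C2C(=O)OC(C)(C)C | intermediate
11 | 9-tert-butyl 8-methyl 10β-methyl-4-oxo-5αH-Δ8-octalin-8,9-dicarboxylate | C[C@]12CCCC(=O)[C@@H]1CCC(C(=O)OC)=C2C(=O)OC(C)(C)C | intermediate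
12 | 9-tert-butyl 8-methyl 10β-methyl-4-oxo-5αH-decalin-8,9-dicarboxylate, mixture of C8/C9 epimers | C[C@]12CCCC(=O)[C@@H]1CCC(C(=O)OC)C2C(=O)OC(C)(C)C | intermediate
13 | 9-tert-butyl 8-methyl 10β-methyl-4-oxo-5αH-trans-decalin-8α,9β-dicarboxylate | C[C@]12CCCC(=O)[C@@H]1CC[C@@H](C(=O)OC)[C@@H]2C(=O)OC(C)(C)C | intermediate
14 | 9-tert-butyl 8-methyl 4-(methoxymethylidene)-10β-methyl-5αH-trans-decalin-8α,9β-dicarboxylate (E/Z) | C[C@]12CCCC(=COC)[C@@H]1CC[C@@H](C(=O)OC)[C@@H]2C(=O)OC(C)(C)C | intermediate
15 | 9-tert-butyl 8-methyl 4-formyl-10β-methyl-5αH-trans-decalin-8α,9β-dicarboxylate (C4 epimers) | C[C@]12CCCC(C=O)[C@@H]1CC[C@@H](C(=O)OC)[C@@H]2C(=O)OC(C)(C)C | intermediate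
16 | 9-tert-butyl 8-methyl 4β-formyl-4α,10β-dimethyl-5αH-trans-decalin-8α,9β-dicarboxylate | C[C@]12CCC[C@](C)(C=O)[C@@H]1CC[C@@H](C(=O)OC)[C@@H]2C(=O)OC(C)(C)C | intermediate
17 | 9β-(tert-butoxycarbonyl)-8α-(methoxycarbonyl)-4α,10β-dimethyl-5αH-trans-decalin-4β-carboxylic acid | C[C@]12CCC[C@](C)(C(=O)O)[C@@H]1CC[C@@H](C(=O)OC)[C@@H]2C(=O)OC(C)(C)C | intermediate
18 | 9β-(tert-butoxycarbonyl)-8α-(hydroxymethyl)-4α,10β-dimethyl-5αH-trans-decalin-4β-carboxylic acid | C[C@]12CCC[C@](C)(C(=O)O)[C@@H]1CC[C@@H](CO)[C@@H]2C(=O)OC(C)(C)C | intermediate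
19 | lactone acid: 4α,10β-dimethyl-5αH-trans-decalin-4β-carboxylic acid with trans-fused γ-lactone C9β–C11(=O)–O–C17H2–C8α | C[C@]12CCC[C@](C)(C(=O)O)[C@@H]1CC[C@H]3COC(=O)[C@H]23 | intermediate
20 | 4-methoxybenzyl ester of 19 | C[C@]12CCC[C@](C)(C(=O)OCc3ccc(OC)cc3)[C@@H]1CC[C@H]4COC(=O)[C@H]24 | intermediate
21 | lactol of 20 (C11 hemiacetal, anomer mixture) | C[C@]12CCC[C@](C)(C(=O)OCc3ccc(OC)cc3)[C@@H]1CC[C@H]4COC(O)[C@H]24 | intermediate
22 | 4-methoxybenzyl 9β-ethenyl-8α-(hydroxymethyl)-4α,10β-dimethyl-5αH-trans-decalin-4β-carboxylate | C[C@]12CCC[C@](C)(C(=O)OCc3ccc(OC)cc3)[C@@H]1CC[C@@H](CO)[C@@H]2C=C | intermediate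
23 | 3-bromofuran-2(5H)-one | O=C1OCC=C1Br | starting material
24 | B-alkyl-9-BBN adduct of 22 (boron on C12; C17 hydroxyl as its 9-BBN borinate) | C[C@]12CCC[C@](C)(C(=O)OCc3ccc(OC)cc3)[C@@H]1CC[C@@H](COB4C5CCCC4CCC5)[C@@H]2CCB6C7CCCC6CCC7 | intermediate
25 | 4-methoxybenzyl ester of the target acid | C[C@]12CCC[C@](C)(C(=O)OCc3ccc(OC)cc3)[C@@H]1CC[C@@H](CO)[C@@H]2CCC4=CCOC4=O | intermediate
26 | (1S,4aR,5S,6R,8aR)-6-(hydroxymethyl)-1,4a-dimethyl-5-[2-(2-oxo-2,5-dihydrofuran-3-yl)ethyl]decahydronaphthalene-1-carboxylic acid (CNP0562063.1) | C[C@]12CCC[C@](C)(C(=O)O)[C@@H]1CC[C@@H](CO)[C@@H]2CCC1=CCOC1=O | target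

**Step count and risks**

Total step count: 18. Longest linear sequence: 18 steps (1 to 26); 2, 7 and 23 are bought.

Steps most likely to fail:

1. Step 5. The catalyst-bound enolate may fail to add to the hindered tetrasubstituted enone, or may add with poor facial discrimination at C10. Fallback with known chemistry, setting out from 8: cyclisation with Cs2CO3 in MeCN (the established base-mediated 6-endo Michael closure) gives the racemic trans-decalin diketo ester F1. Condensation with one equivalent of (S)-1-phenylethylamine (cat. AcOH, toluene, removal of water) gives the β-enamino ester of the 10β-methyl series F2 and its diastereomer from the enantiomeric decalin F3, which are separated by chromatography or crystallisation. Hydrolysis of F2 with aqueous HCl in THF returns to the route at 9.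

2. Step 17. Base-induced ring opening or double-bond migration of the bromobutenolide, or protodeboronation and β-hydride elimination outrunning transmetalation, may erode the coupling. Fallback setting out from 22: silylation (TBSCl, imidazole, DMF) gives the tert-butyldimethylsilyl ether F4. Hydroboration–oxidation (9-BBN, THF; then NaBO3) gives the primary C12 alcohol F5, and I2, PPh3 and imidazole give the primary iodide F6. Alkylation of the lithium enolate of 3-(phenylsulfanyl)oxolan-2-one (LiN(i-Pr)2, THF/HMPA, −78 °C to rt) gives the α-(phenylsulfanyl) lactone F7. Oxidation with mCPBA at −78 °C gives the sulfoxide F8, and thermal syn-elimination in toluene at 110 °C gives the silyl-protected butenolide F9. TFA in wet CH2Cl2 with anisole then removes the silyl ether and the 4-methoxybenzyl ester together and comes back to the route at 26.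

3. Step 9. The ylide may enolise the hindered C4 ketone in place of adding to it, so that little olefin forms. Fallback setting out from 13: Corey–Chaykovsky methylenation with dimethylsulfonium methylide (Me3SI, KOtBu, DMSO/THF, 0 °C) gives the C4 spiro-epoxide F10. Meinwald rearrangement with BF3·OEt2 in CH2Cl2 at −78 °C (1,2-hydride shift to the tertiary cation at C4) comes back to the route at aldehyde 15.

Further compounds
F1 | step 5 | racemic tert-butyl 10-methyl-4,8-dioxo-trans-decalin-9-carboxylate (9 and its enantiomer) | C[C@]12CCCC(=O)[C@@H]1CCC(=O)[C@@H]2C(=O)OC(C)(C)C.C[C@@]12CCCC(=O)[C@H]1CCC(=O)[C@H]2C(=O)OC(C)(C)C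
F2 | step 5 | β-enamino ester of 9 with (S)-1-phenylethylamine (nitrogen on C8, 10β-methyl series) | C[C@]12CCCC(=O)[C@@H]1CCC(N[C@@H](C)c3ccccc3)=C2C(=O)OC(C)(C)C
F3 | step 5 | β-enamino ester of the enantiomer of 9 with (S)-1-phenylethylamine | C[C@@]12CCCC(=O)[C@H]1CCC(N[C@@H](C)c3ccccc3)=C2C(=O)OC(C)(C)C
F4 | step 17 | tert-butyldimethylsilyl ether of 22 | C[C@]12CCC[C@](C)(C(=O)OCc3ccc(OC)cc3)[C@@H]1CC[C@@H](CO[Si](C)(C)C(C)(C)C)[C@@H]2C=C
F5 | step 17 | primary C12 alcohol from F4 | C[C@]12CCC[C@](C)(C(=O)OCc3ccc(OC)cc3)[C@@H]1CC[C@@H](CO[Si](C)(C)C(C)(C)C)[C@@H]2CCO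
F6 | step 17 | primary C12 iodide from F5 | C[C@]12CCC[C@](C)(C(=O)OCc3ccc(OC)cc3)[C@@H]1CC[C@@H](CO[Si](C)(C)C(C)(C)C)[C@@H]2CCI
F7 | step 17 | α-(phenylsulfanyl) lactone (C13 epimers) | C[C@]12CCC[C@](C)(C(=O)OCc3ccc(OC)cc3)[C@@H]1CC[C@@H](CO[Si](C)(C)C(C)(C)C)[C@@H]2CCC4(Sc5ccccc5)CCOC4=O
F8 | step 17 | sulfoxide of F7 | C[C@]12CCC[C@](C)(C(=O)OCc3ccc(OC)cc3)[C@@H]1CC[C@@H](CO[Si](C)(C)C(C)(C)C)[C@@H]2CCC4(S(=O)c5ccccc5)CCOC4=O
F9 | step 17 | tert-butyldimethylsilyl ether of 25 | C[C@]12CCC[C@](C)(C(=O)OCc3ccc(OC)cc3)[C@@H]1CC[C@@H](CO[Si](C)(C)C(C)(C)C)[C@@H]2CCC4=CCOC4=O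
F10 | step 9 | C4 spiro-epoxide of 13 (C4 epimers) | C[C@]12CCCC3(CO3)[C@@H]1CC[C@@H](C(=O)OC)[C@@H]2C(=O)OC(C)(C)C
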